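The route rests on cutting the ring-fusion bond C5–C10 together with C6–C7 (eremophilane numbering), which opens both carbocycles to one acyclic chain. The key step is a thermal intramolecular Diels–Alder reaction. A 1-silyloxy vinylallene, C10=C9–C8(OTBS)=C7=C11Me2, adds to the unactivated isopropenyl group C5(Me)=C6H2 across the C1–C4 tether. One operation closes rings A and B and builds quaternary C5 and C10. The distal allene bond remains as the C7 isopropylidene, and C8=C9 remains as a silyl enol ether for C9 hydroxylation. The step thus exploits the ring-B array C7(=CMe2)–C8(=O)–C9(OH). The precursor carries only C3 and C4, set by one allylboration.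

Key step: step 7

Remark on numbering: ring A = C1–C5 and C10 (C3 bears the ester oxygen, C4 the secondary methyl C15, C5 the angular methyl C14). Ring B = C5–C10 (C6 is CH2, C7 bears the isopropylidene C11–C13, C8 is the ketone, C9 the carbinol). β is the face of the C5 methyl group, and the target is 3R,4R,5R,9S,10R.

Assumption: the sense of induction of the TRIP acid is taken from the benzaldehyde/allyl-Bpin model, in which the (R)-acid leads to Re-face attack. The (S)-acid is therefore specified for the required Si-face attack, and the antipodal acid is used if the trisubstituted reagent responds oppositely.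

Step 1
Reactants: 1 (Z)-2-bromobut-2-ene; 2 2-(chloromethyl)-4,4,5,5-tetramethyl-1,3,2-dioxaborolane
Product: 5 (Z)-4,4,5,5-tetramethyl-2-(2-methylbut-2-en-1-yl)-1,3,2-dioxaborolane, via alkenyllithium 3 (not isolated), via borate complex 4 (not isolated)
Conditions: t-BuLi (2 equiv), Et2O, −78 °C; then 2, −78 °C to rt
Reagents that add atoms: none
Why: Bromine–lithium exchange with retention of alkene geometry, addition of 3 to boron and a 1,2-metallate shift with loss of chloride (Matteson-type homologation) should give the allylboronate with the γ-methyl group cis to CH2B, and pinacol allylboronates do not scramble by borotropic shift.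

Step 2
Reactants: 5 (Z)-allylboronate; 6 pent-4-ynal
Product: 8 (3R,4R)-2,3-dimethyloct-1-en-7-yn-4-ol, via homoallyl borate 7 (not isolated)
Conditions: (S)-TRIP (5 mol %), 4 Å MS, PhMe, −30 °C; aq NaHCO3 work-up
Reagents that add atoms: none
Why: Chiral-phosphoric-acid-catalysed allylboration through a closed chair transition state, in which the Z γ-methyl group is axial and gives the syn C3/C4 pair while the acid, bound to a boronate oxygen and the formyl hydrogen, selects the Si face of 6 and so sets C3 (R) and C4 (R).

Step 3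
Reactants: 8 (3R,4R)-2,3-dimethyloct-1-en-7-yn-4-ol
Product: 9 triethyl{[(3R,4R)-2,3-dimethyloct-1-en-7-yn-4-yl]oxy}silane
Conditions: TESCl, imidazole, CH2Cl2, 0 °C to rt
Reagents that add atoms: chlorotriethylsilane CC[Si](Cl)(CC)CC
Why: Standard silylation of a secondary alcohol, with TES chosen because it survives the organometallic, thermal and buffered peracid steps yet can later be cleaved beside a secondary TBS ether.

Step 4
Reactants: 9 TES ether; 10 but-2-ynal
Product: 14 (3R,4R,7E)-2,3-dimethyl-4-(triethylsilyloxy)dodeca-1,7-dien-10-yn-9-ol (both C9 epimers of the chain name), via alkenylzirconocene 11 (not isolated), via alkenylzinc 12 (not isolated), via zinc alkoxide 13 (not isolated)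
Conditions: Cp2Zr(H)Cl, CH2Cl2, rt; Me2Zn, PhMe, −65 °C; then 10, 0 °C; aq NH4Cl
Reagents that add atoms: none
Why: Syn hydrozirconation of the terminal alkyne, much faster than attack on the hindered 1,1-disubstituted alkene, fixes the E C9=C10 bond, and zirconium-to-zinc transmetalation allows 1,2-addition to the ynal, the new carbinol centre being erased in step 5.

Step 5
Reactants: 14 dienynol
Product: 15 (3R,4R,7E)-2,3-dimethyl-4-(triethylsilyloxy)dodeca-1,7-dien-10-yn-9-one
Conditions: activated MnO2, CH2Cl2, rt
Reagents that add atoms: none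
Why: Chemoselective MnO2 oxidation of a doubly activated (allylic and propargylic) alcohol, to which the silyl ether and the isolated alkene are inert.

Step 6
Reactants: 15 cross-conjugated enynone
Product: 17 (3R,4R,7E)-9-(tert-butyldimethylsilyloxy)-2,3,11-trimethyl-4-(triethylsilyloxy)dodeca-1,7,9,10-tetraene, via lithium allenolate 16 (not isolated)
Conditions: Me2CuLi (from CuI, 2 MeLi), Et2O/THF, −78 °C; then TBSOTf, −78 to 0 °C; Et3N, cold aq NaHCO3
Reagents that add atoms: lithium dimethylcuprate [Li+].C[Cu-]C; tert-butyldimethylsilyl trifluoromethanesulfonate CC(C)(C)[Si](C)(C)OS(=O)(=O)C(F)(F)F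
Why: Conjugate addition of a Gilman cuprate to the ynone terminus C11, which is more electrophilic toward cuprates than the β-alkyl enone carbon C10, gives an allenolate that the hard silyl triflate should trap on oxygen (1,4-addition with enolate O-silylation), so C13 and the TBS group are installed together.

Step 7
Reactants: 17 silyloxy vinylallene
Product: 18 8-(tert-butyldimethylsilyloxy)-3α-(triethylsilyloxy)-10αH-eremophila-7(11),8-diene (trans-fused, 4β,5β-dimethyl)
Conditions: PhMe (0.01 M), BHT (cat.), base-washed sealed tube, 130 °C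
Reagents that add atoms: none
Why: The mechanism is a concerted, asynchronous [4π+2π] cycloaddition of the s-cis diene C10=C9–C8=C7 with C5=C6 that bonds C10 to C5 and C7 to C6; the proximal allene bond serves as the second diene bond, and the sp carbon C7 removes the inside substituent that normally slows terminally substituted dienes. The closest known reaction type is the type-1 intramolecular Diels–Alder reaction of 1-silyloxy vinylallenes with unactivated tethered alkenes, a cyclisation of the 1,7,9-decatriene class. Ring B is the six-membered cycloaddition ring, and ring A closes at the same time as the fused tether ring, its four-atom chain C1–C4 folded as a chair. C5 is controlled by C4 and C3: with C4–H eclipsing C5=C6 (A1,3 strain) and both the C4 methyl and C3–OTES equatorial, the diene reaches only one alkene face, which places the C5 methyl cis to the C4 methyl. C10 follows from the E geometry of C9=C10 and the anti (tether-exo, methyl-endo) transition state, in which the diene sits equatorially on the forming chair and gives the trans fusion (10α-H), whereas the syn alternative needs an axial diene with two syn-axial contacts. The step needs periselectivity, secured by acid-free conditions that keep the distal allene bond and both silyl ethers untouched and close hydrolysis and Nazarov-type paths, and it needs ring-fusion selectivity, which rests only on these conformational preferences and is the weak point.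

Step 8
Reactants: 18 silyl dienol ether
Product: 20 9α-(tert-butyldimethylsilyloxy)-3α-(triethylsilyloxy)-10αH-eremophil-7(11)-en-8-one, via silyloxy epoxide 19 (not isolated)
Conditions: mCPBA (1.05 equiv), CH2Cl2/pH 7 phosphate buffer, −10 to 0 °C
Reagents that add atoms: 3-chloroperoxybenzoic acid O=C(OO)c1cccc(Cl)c1
Why: Rubottom oxidation, in which the peracid should attack the most electron-rich double bond, the silyl enol ether C8=C9, from the α face opposite the axial C5 methyl group, and opening of 19 with 1,4-silyl migration gives the 9α (equatorial, also thermodynamically preferred) silyloxy ketone, so C9 is set and protected in one step.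

Step 9
Reactants: 20 bis-silyl ether
Product: 21 9α-(tert-butyldimethylsilyloxy)-3α-hydroxy-10αH-eremophil-7(11)-en-8-one
Conditions: PPTS (cat.), MeOH/CH2Cl2, 0 °C
Reagents that add atoms: none
Why: Acid-catalysed methanolysis distinguishes the less hindered triethylsilyl ether from the tert-butyldimethylsilyl ether (selective desilylation) and touches no stereocentre.

Step 10
Reactants: 22 (E)-non-3-en-2-one; 23 triethyl (E)-4-phosphonocrotonate
Product: 25 ethyl (2E,4E,6E)-5-methyldodeca-2,4,6-trienoate, via lithiated phosphonate 24 (not isolated)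
Conditions: 23, LiHMDS, THF/DMPU, −78 °C; then 22, −78 °C to rt; chromatography
Reagents that add atoms: none
Why: Vinylogous Horner–Wadsworth–Emmons olefination of a methyl ketone, in which 2E comes from 23, 6E from 22, and the new C4=C5 bond should form mainly E because heptenyl is larger than methyl, the minor 4Z isomer being removed by chromatography.

Step 11
Reactants: 25 ethyl trienoate
Product: 27 (2E,4E,6E)-5-methyldodeca-2,4,6-trienoic acid, via lithium carboxylate 26 (not isolated)
Conditions: LiOH, THF/MeOH/H2O, rt; then 1 M HCl to pH 3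
Reagents that add atoms: lithium hydroxide [Li+].[OH-]
Why: Saponification of an unhindered ethyl ester under conditions that should not isomerise the triene.

Step 12
Reactants: 21 C3 alcohol; 27 trienoic acid
Product: 28 9α-(tert-butyldimethylsilyloxy)-8-oxo-10αH-eremophil-7(11)-en-3α-yl (2E,4E,6E)-5-methyldodeca-2,4,6-trienoate
Conditions: DCC, DMAP (cat.), CH2Cl2, 0 °C to rt
Reagents that add atoms: none
Why: Steglich esterification acylates the only free hydroxyl, the equatorial C3–OH, with retention at C3.

Step 13
Reactants: 28 silyl-protected ester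
Product: 29 target, (3R,4R,5R,9S,10R)-9-hydroxy-8-oxoeremophil-7(11)-en-3-yl (2E,4E,6E)-5-methyldodeca-2,4,6-trienoate
Conditions: HF·pyridine, THF, 0 °C to rt (plastic vessel)
Reagents that add atoms: none
Why: Fluoride-mediated silyl ether cleavage under mildly acidic conditions avoids base-induced ketol isomerisation, ester cleavage and triene isomerisation.

Compound list
1 | (Z)-2-bromobut-2-ene | C/C=C(Br)/C | starting material
2 | 2-(chloromethyl)-4,4,5,5-tetramethyl-1,3,2-dioxaborolane | ClCB1OC(C)(C)C(C)(C)O1 | starting material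
3 | (E)-but-2-en-2-yllithium (C4 methyl cis to Li) | C/C=C(/C)[Li] | intermediate
4 | lithium [(E)-but-2-en-2-yl](chloromethyl)pinacolatoborate | [Li+].C/C=C(/C)[B-]1(CCl)OC(C)(C)C(C)(C)O1 | intermediate
5 | (Z)-4,4,5,5-tetramethyl-2-(2-methylbut-2-en-1-yl)-1,3,2-dioxaborolane | C/C=C(/C)CB1OC(C)(C)C(C)(C)O1 | intermediate
6 | pent-4-ynal | C#CCCC=O | starting material
7 | 2-{[(3R,4R)-2,3-dimethyloct-1-en-7-yn-4-yl]oxy}-4,4,5,5-tetramethyl-1,3,2-dioxaborolane | C#CCC[C@@H](OB1OC(C)(C)C(C)(C)O1)[C@H](C)C(C)=C | intermediate
8 | (3R,4R)-2,3-dimethyloct-1-en-7-yn-4-ol | C#CCC[C@@H](O)[C@H](C)C(C)=C | intermediate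
9 | triethyl{[(3R,4R)-2,3-dimethyloct-1-en-7-yn-4-yl]oxy}silane | C#CCC[C@@H](O[Si](CC)(CC)CC)[C@H](C)C(C)=C | intermediate
10 | but-2-ynal | CC#CC=O | starting material
11 | chlorobis(cyclopentadienyl)[(1E,5R,6R)-6,7-dimethyl-5-(triethylsilyloxy)octa-1,7-dien-1-yl]zirconium | Cl[Zr](/C=C/CC[C@@H](O[Si](CC)(CC)CC)[C@H](C)C(C)=C)(C1C=CC=C1)C1C=CC=C1 | intermediate
12 | methyl[(1E,5R,6R)-6,7-dimethyl-5-(triethylsilyloxy)octa-1,7-dien-1-yl]zinc | C[Zn]/C=C/CC[C@@H](O[Si](CC)(CC)CC)[C@H](C)C(C)=C | intermediate
13 | methylzinc alkoxide of 14 | C[Zn]OC(C#CC)/C=C/CC[C@@H](O[Si](CC)(CC)CC)[C@H](C)C(C)=C | intermediate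
14 | (3R,4R,7E)-2,3-dimethyl-4-(triethylsilyloxy)dodeca-1,7-dien-10-yn-9-ol (carbinol epimers) | CC#CC(O)/C=C/CC[C@@H](O[Si](CC)(CC)CC)[C@H](C)C(C)=C | intermediate
15 | (3R,4R,7E)-2,3-dimethyl-4-(triethylsilyloxy)dodeca-1,7-dien-10-yn-9-one | CC#CC(=O)/C=C/CC[C@@H](O[Si](CC)(CC)CC)[C@H](C)C(C)=C | intermediate
16 | lithium (3R,4R,7E)-2,3,11-trimethyl-4-(triethylsilyloxy)dodeca-1,7,9,10-tetraen-9-olate | [Li+].CC(C)=C=C([O-])/C=C/CC[C@@H](O[Si](CC)(CC)CC)[C@H](C)C(C)=C | intermediate
17 | (3R,4R,7E)-9-(tert-butyldimethylsilyloxy)-2,3,11-trimethyl-4-(triethylsilyloxy)dodeca-1,7,9,10-tetraene | CC(C)=C=C(O[Si](C)(C)C(C)(C)C)/C=C/CC[C@@H](O[Si](CC)(CC)CC)[C@H](C)C(C)=C | intermediate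
18 | 8-(tert-butyldimethylsilyloxy)-3α-(triethylsilyloxy)-10αH-eremophila-7(11),8-diene | CC[Si](CC)(CC)O[C@@H]1CC[C@H]2C=C(O[Si](C)(C)C(C)(C)C)C(=C(C)C)C[C@]2(C)[C@H]1C | intermediate
19 | 8α,9α-epoxy-8β-(tert-butyldimethylsilyloxy)-3α-(triethylsilyloxy)-10αH-eremophil-7(11)-ene | CC[Si](CC)(CC)O[C@@H]1CC[C@H]2[C@@H]3O[C@]3(O[Si](C)(C)C(C)(C)C)C(=C(C)C)C[C@]2(C)[C@H]1C | intermediate
20 | 9α-(tert-butyldimethylsilyloxy)-3α-(triethylsilyloxy)-10αH-eremophil-7(11)-en-8-one | CC[Si](CC)(CC)O[C@@H]1CC[C@H]2[C@H](O[Si](C)(C)C(C)(C)C)C(=O)C(=C(C)C)C[C@]2(C)[C@H]1C | intermediate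
21 | 9α-(tert-butyldimethylsilyloxy)-3α-hydroxy-10αH-eremophil-7(11)-en-8-one | O[C@@H]1CC[C@H]2[C@H](O[Si](C)(C)C(C)(C)C)C(=O)C(=C(C)C)C[C@]2(C)[C@H]1C | intermediate
22 | (E)-non-3-en-2-one | CCCCC/C=C/C(C)=O | starting material
23 | triethyl (E)-4-phosphonocrotonate | CCOC(=O)/C=C/CP(=O)(OCC)OCC | starting material
24 | lithiated triethyl 4-phosphonocrotonate | [Li+].CCOC(=O)/C=C/[CH-]P(=O)(OCC)OCC | intermediate
25 | ethyl (2E,4E,6E)-5-methyldodeca-2,4,6-trienoate | CCCCC/C=C/C(C)=C/C=C/C(=O)OCC | intermediate
26 | lithium (2E,4E,6E)-5-methyldodeca-2,4,6-trienoate | [Li+].CCCCC/C=C/C(C)=C/C=C/C(=O)[O-] | intermediate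
27 | (2E,4E,6E)-5-methyldodeca-2,4,6-trienoic acid | CCCCC/C=C/C(C)=C/C=C/C(=O)O | intermediate
28 | 9α-(tert-butyldimethylsilyloxy)-8-oxo-10αH-eremophil-7(11)-en-3α-yl (2E,4E,6E)-5-methyldodeca-2,4,6-trienoate | CCCCC/C=C/C(C)=C/C=C/C(=O)O[C@@H]1CC[C@H]2[C@H](O[Si](C)(C)C(C)(C)C)C(=O)C(=C(C)C)C[C@]2(C)[C@H]1C | intermediate
29 | (3R,4R,5R,9S,10R)-9-hydroxy-8-oxoeremophil-7(11)-en-3-yl (2E,4E,6E)-5-methyldodeca-2,4,6-trienoate | CCCCC/C=C/C(C)=C/C=C/C(=O)O[C@@H]1CC[C@H]2[C@H](O)C(=O)C(=C(C)C)C[C@]2(C)[C@H]1C | target

Total step count: 13. Longest linear sequence: 11 steps (steps 1–9, 12, 13).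

Steps most likely to fail

Step 7. The anti and syn foldings of the tether may not be discriminated well, which would erode the ring-fusion selectivity at C10. The fallback sets out from 18 as obtained and moves the control of C10 from the cycloaddition to a stereoelectronically controlled reduction. Saegusa–Ito dehydrogenation (Pd(OAc)2, MeCN) erases C10 and should give 3α-(triethylsilyloxy)eremophila-7(11),9-dien-8-one F1. Dissolving-metal reduction (Li, NH3/THF, 1 equiv t-BuOH, −78 °C) should reduce the less substituted C9=C10 bond of the cross-conjugated dienone, with axial protonation at C10 giving the trans fusion. After removal of ammonia the regiodefined enolate is trapped with TBSOTf, and the route is rejoined at 18 as a single ring-fusion isomer.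

Step 6. The cuprate may add competitively at the enone carbon C10, or the allenolate may be silylated on carbon or protonated instead of silylated on oxygen. The fallback sets out from 14 and bypasses 15. Silylation (TBSCl, imidazole) gives (3R,4R,7E)-9-(tert-butyldimethylsilyloxy)-2,3-dimethyl-4-(triethylsilyloxy)dodeca-1,7-dien-10-yne F2. Deprotonation of its doubly activated carbinol C–H (s-BuLi, THF, −78 °C) gives the delocalised silyloxy-substituted anion, the same species that forms when an alkynyllithium adds to an α,β-unsaturated acylsilane and a Brook rearrangement follows. Methylation with MeI at the alkyne terminus rejoins the route at 17.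

Step 2. The catalyst may discriminate the aldehyde faces poorly with a trisubstituted allylboronate and an unbranched aliphatic aldehyde, which would lower the enantiopurity. The fallback sets out from 6 and replaces catalyst control by auxiliary control.
- An Evans syn aldol reaction with (S)-4-benzyl-3-propionyloxazolidin-2-one (Bu2BOTf, Et3N, CH2Cl2, −78 to 0 °C) gives (S)-4-benzyl-3-[(2S,3R)-3-hydroxy-2-methylhept-6-ynoyl]oxazolidin-2-one F3.
- Transamidation (MeONHMe·HCl, AlMe3) gives (2S,3R)-3-hydroxy-N-methoxy-N,2-dimethylhept-6-ynamide F4.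
- Silylation (TESCl, imidazole) gives (2S,3R)-N-methoxy-N,2-dimethyl-3-(triethylsilyloxy)hept-6-ynamide F5.
- Excess MeMgBr gives (3S,4R)-3-methyl-4-(triethylsilyloxy)oct-7-yn-2-one F6.
- Wittig methylenation (Ph3P=CH2, THF, 0 °C) rejoins the route at 9.

Further compounds
F1 | step 7 | 3α-(triethylsilyloxy)eremophila-7(11),9-dien-8-one | CC[Si](CC)(CC)O[C@@H]1CCC2=CC(=O)C(=C(C)C)C[C@]2(C)[C@H]1C
F2 | step 6 | (3R,4R,7E)-9-(tert-butyldimethylsilyloxy)-2,3-dimethyl-4-(triethylsilyloxy)dodeca-1,7-dien-10-yne (C9 epimers) | CC#CC(O[Si](C)(C)C(C)(C)C)/C=C/CC[C@@H](O[Si](CC)(CC)CC)[C@H](C)C(C)=C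
F3 | step 2 | (S)-4-benzyl-3-[(2S,3R)-3-hydroxy-2-methylhept-6-ynoyl]oxazolidin-2-one | C#CCC[C@@H](O)[C@H](C)C(=O)N1[C@@H](Cc2ccccc2)COC1=O
F4 | step 2 | (2S,3R)-3-hydroxy-N-methoxy-N,2-dimethylhept-6-ynamide | C#CCC[C@@H](O)[C@H](C)C(=O)N(C)OC
F5 | step 2 | (2S,3R)-N-methoxy-N,2-dimethyl-3-(triethylsilyloxy)hept-6-ynamide | C#CCC[C@@H](O[Si](CC)(CC)CC)[C@H](C)C(=O)N(C)OC
F6 | step 2 | (3S,4R)-3-methyl-4-(triethylsilyloxy)oct-7-yn-2-one | C#CCC[C@@H](O[Si](CC)(CC)CC)[C@H](C)C(C)=O
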